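**Assumption:** the target SMILES contains no stereocentre or stereogenic double bond, so the compound is achiral and no enantiocontrol is needed.

## Retrosynthetic overview

1. Cut the depside ester C–O bond: a ring A salicylic acid (3-chloro-2-hydroxy-4-methoxy-6-pentylbenzoic acid) and a ring B phenol carrying CHO as a latent CO2H (2,4-dihydroxy-6-pentylbenzaldehyde).
2. Both arenes come from one building block, 1,3-dimethoxy-5-pentylbenzene. Ring A: chlorination between the two OMe groups, formylation, ortho-demethylation, oxidation. Ring B: demethylation, formylation.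
3. Key C–C disconnection: the aryl–CH2 bond of that building block, from 1-bromo-3,5-dimethoxybenzene and pentanal. The aldehyde carbon is used as a carbanion through its hydrazone under nickel catalysis, so two normally electrophilic carbons are joined.
4. No ring is formed; both benzene rings are bought intact in the aryl bromide.

## Route

Step 1
Reactants: 1 1-bromo-3,5-dimethoxybenzene; 2 pentanal; 3 hydrazine monohydrate
Product: 5 1,3-dimethoxy-5-pentylbenzene, via pentanal hydrazone 4 (not isolated)
Conditions: 2 (1.5 equiv), 3 (1.6 equiv), THF, rt, 30 min; then 1, Ni(cod)2 (10 mol %), PMe3 (20 mol %), DBU (2 equiv), THF, 80 °C, 24 h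
Reagents that add atoms: none
Why: Nickel-catalysed denitrogenative cross-coupling of an N-unsubstituted aldehyde hydrazone with an aryl bromide (Wolff–Kishner-type carbonyl umpolung): oxidative addition of 1 to zerovalent nickel, N-coordination and deprotonation of 4, C–C bond formation at the former carbonyl carbon and loss of N2 install the whole pentyl chain in one operation; aliphatic hydrazones are the less forgiving partners in this known reaction class, and no stereocentre is formed.

Step 2
Reactants: 5 1,3-dimethoxy-5-pentylbenzene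
Product: 6 5-pentylbenzene-1,3-diol (olivetol)
Conditions: pyridinium chloride (6 equiv), neat, 200 °C, 3 h
Reagents that add atoms: none
Why: Double O-demethylation by SN2 attack of chloride on the protonated aryl methyl ethers in molten pyridinium chloride, the classical ether cleavage used for olivetol; the alkyl chain is inert.

Step 3
Reactants: 6 5-pentylbenzene-1,3-diol
Product: 8 2,4-dihydroxy-6-pentylbenzaldehyde, via iminium chloride 7 (not isolated)
Conditions: POCl3 (1.5 equiv), DMF, 0 °C → rt, 2 h; then H2O, 50 °C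
Reagents that add atoms: N,N-dimethylformamide CN(C)C=O (CH=NMe2 of 7, formyl carbon of 8); phosphoryl chloride O=P(Cl)(Cl)Cl (chloride counter-ion of 7 only); water O (carbonyl oxygen of 8)
Why: Vilsmeier–Haack formylation at C4 of the resorcinol (para to one OH, ortho to the other), as in orcinol → orcylaldehyde, with the minor 2-formyl isomer removed by crystallisation and the iminium salt hydrolysed on work-up.

Step 4
Reactants: 5 1,3-dimethoxy-5-pentylbenzene
Product: 10 2-chloro-1,3-dimethoxy-5-pentylbenzene, via aryllithium 9 (not isolated)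
Conditions: n-BuLi (1.1 equiv), THF, 0 °C → rt, 2 h; then C2Cl6 (1.2 equiv), −78 °C → rt
Reagents that add atoms: n-butyllithium [Li]CCCC (Li of 9 only); hexachloroethane ClC(Cl)(Cl)C(Cl)(Cl)Cl (Cl)
Why: Directed ortho-metalation at the position flanked by both OMe groups followed by electrophilic chlorination puts Cl regiospecifically between the two oxygens and leaves two ring positions that are equivalent by symmetry.

Step 5
Reactants: 10 2-chloro-1,3-dimethoxy-5-pentylbenzene
Product: 12 3-chloro-2,4-dimethoxy-6-pentylbenzaldehyde, via chloro ether 11 (not isolated)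
Conditions: Cl2CHOMe (1.5 equiv), TiCl4 (2.2 equiv), CH2Cl2, −78 → 0 °C, 1 h; then ice, 1 M HCl
Reagents that add atoms: dichloromethyl methyl ether COC(Cl)Cl (CH(Cl)OMe of 11, formyl carbon of 12); water O (carbonyl oxygen of 12)
Why: Rieche formylation (Friedel–Crafts type) at the only free ring position, which is para to one OMe and ortho to the other and is the same on either side by symmetry, so only one regioisomer can form.

Step 6
Reactants: 12 3-chloro-2,4-dimethoxy-6-pentylbenzaldehyde
Product: 14 3-chloro-2-hydroxy-4-methoxy-6-pentylbenzaldehyde, via aryl dichloroborinate 13 (not isolated)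
Conditions: BCl3 (1.2 equiv, 1 M in CH2Cl2), CH2Cl2, −78 → 0 °C, 1 h; then H2O
Reagents that add atoms: boron trichloride ClB(Cl)Cl (BCl2 of 13 only)
Why: Chelation-controlled Lewis-acid ether cleavage: BCl3 bound to the aldehyde oxygen removes only the ortho methyl ether through a six-membered chelate, while the para OMe cannot chelate and survives.

Step 7
Reactants: 14 3-chloro-2-hydroxy-4-methoxy-6-pentylbenzaldehyde
Product: 15 3-chloro-2-hydroxy-4-methoxy-6-pentylbenzoic acid
Conditions: NaClO2 (3 equiv), NaH2PO4 (3 equiv), 2-methyl-2-butene (10 equiv), t-BuOH/H2O 3:1, rt, 6 h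
Reagents that add atoms: sodium chlorite [Na+].[O-]Cl=O (one O)
Why: Pinnick (Lindgren) oxidation of the salicylaldehyde to the salicylic acid, with the alkene scavenging HOCl so that the free C5 position of the electron-rich ring is not chlorinated.

Step 8
Reactants: 15 3-chloro-2-hydroxy-4-methoxy-6-pentylbenzoic acid; 8 2,4-dihydroxy-6-pentylbenzaldehyde
Product: 17 4-formyl-3-hydroxy-5-pentylphenyl 3-chloro-2-hydroxy-4-methoxy-6-pentylbenzoate, via mixed anhydride 16 (not isolated)
Conditions: (CF3CO)2O (3 equiv), toluene, rt, 4 h; then aq. NaHCO3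
Reagents that add atoms: trifluoroacetic anhydride O=C(OC(=O)C(F)(F)F)C(F)(F)F (CF3CO of 16 only)
Why: Trifluoroacetic-anhydride-mediated depside esterification through the aroyl trifluoroacetate: the free 4-OH of 8 is acylated, whereas the two ortho-hydroxyls (on 8 and on 15) are hydrogen-bonded to their carbonyl groups and stay unreactive.

Step 9
Reactants: 17 4-formyl-3-hydroxy-5-pentylphenyl 3-chloro-2-hydroxy-4-methoxy-6-pentylbenzoate
Product: 18 4-[(3-chloro-2-hydroxy-4-methoxy-6-pentylbenzoyl)oxy]-2-hydroxy-6-pentylbenzoic acid (3-chloroperlatolic acid)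
Conditions: NaClO2 (3 equiv), NaH2PO4 (3 equiv), 2-methyl-2-butene (20 equiv), t-BuOH/THF/H2O, 0 °C → rt, 8 h
Reagents that add atoms: sodium chlorite [Na+].[O-]Cl=O (one O)
Why: Pinnick oxidation unmasks the ring B carboxylic acid under buffered, mildly acidic conditions that leave the aryl ester, the aryl chloride and the phenols untouched, so no protecting group has to be removed at the end.

## Compound list

1 | 1-bromo-3,5-dimethoxybenzene | COc1cc(Br)cc(OC)c1 | starting material
2 | pentanal | CCCCC=O | starting material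
3 | hydrazine monohydrate | NN.O | starting material
4 | (E)-pentanal hydrazone (pentylidenehydrazine) | CCCC/C=N/N | intermediate
5 | 1,3-dimethoxy-5-pentylbenzene | CCCCCc1cc(OC)cc(OC)c1 | intermediate
6 | 5-pentylbenzene-1,3-diol (olivetol) | CCCCCc1cc(O)cc(O)c1 | intermediate
7 | N-[(2,4-dihydroxy-6-pentylphenyl)methylidene]-N-methylmethanaminium chloride | CCCCCc1cc(O)cc(O)c1C=[N+](C)C.[Cl-] | intermediate
8 | 2,4-dihydroxy-6-pentylbenzaldehyde | CCCCCc1cc(O)cc(O)c1C=O | intermediate
9 | (2,6-dimethoxy-4-pentylphenyl)lithium | CCCCCc1cc(OC)c([Li])c(OC)c1 | intermediate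
10 | 2-chloro-1,3-dimethoxy-5-pentylbenzene | CCCCCc1cc(OC)c(Cl)c(OC)c1 | intermediate
11 | 3-chloro-1-[chloro(methoxy)methyl]-2,4-dimethoxy-6-pentylbenzene (racemic, centre lost on hydrolysis) | CCCCCc1cc(OC)c(Cl)c(OC)c1C(Cl)OC | intermediate
12 | 3-chloro-2,4-dimethoxy-6-pentylbenzaldehyde | CCCCCc1cc(OC)c(Cl)c(OC)c1C=O | intermediate
13 | dichloro(2-chloro-6-formyl-3-methoxy-5-pentylphenoxy)borane | CCCCCc1cc(OC)c(Cl)c(OB(Cl)Cl)c1C=O | intermediate
14 | 3-chloro-2-hydroxy-4-methoxy-6-pentylbenzaldehyde | CCCCCc1cc(OC)c(Cl)c(O)c1C=O | intermediate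
15 | 3-chloro-2-hydroxy-4-methoxy-6-pentylbenzoic acid | CCCCCc1cc(OC)c(Cl)c(O)c1C(=O)O | intermediate
16 | 3-chloro-2-hydroxy-4-methoxy-6-pentylbenzoic trifluoroacetic anhydride | CCCCCc1cc(OC)c(Cl)c(O)c1C(=O)OC(=O)C(F)(F)F | intermediate
17 | 4-formyl-3-hydroxy-5-pentylphenyl 3-chloro-2-hydroxy-4-methoxy-6-pentylbenzoate | CCCCCc1cc(OC(=O)c2c(CCCCC)cc(OC)c(Cl)c2O)cc(O)c1C=O | intermediate
18 | 4-[(3-chloro-2-hydroxy-4-methoxy-6-pentylbenzoyl)oxy]-2-hydroxy-6-pentylbenzoic acid | CCCCCc1cc(OC(=O)c2c(CCCCC)cc(OC)c(Cl)c2O)cc(O)c1C(=O)O | target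

## Step count and risks

Total steps: 9. Longest linear sequence: 7 (steps 1, 4, 5, 6, 7, 8, 9); the ring B branch (steps 2 and 3) joins at step 8.

**Step 1** is the riskiest: an aliphatic hydrazone can give N-arylation, azine formation or simple Wolff–Kishner reduction instead of C-arylation. The fallback sets out from 1 and comes back at 5, keeping the polarity reversal but using a classical acyl-anion equivalent. Bromine–lithium exchange on 1 (n-BuLi, THF, −78 °C) gives (3,5-dimethoxyphenyl)lithium F1, which is quenched with DMF to 3,5-dimethoxybenzaldehyde F2 (also a cheap catalogue compound). Propane-1,3-dithiol and BF3·OEt2 in CH2Cl2 convert it into 2-(3,5-dimethoxyphenyl)-1,3-dithiane F3. Deprotonation with n-BuLi (THF, −30 °C) gives 2-(3,5-dimethoxyphenyl)-2-lithio-1,3-dithiane F4, which is alkylated with 1-bromobutane to 2-butyl-2-(3,5-dimethoxyphenyl)-1,3-dithiane F5. Raney nickel in refluxing EtOH desulfurises F5 to 5.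

**Step 8** may fail because the acid is di-ortho-substituted and carries a free ortho-OH, and because the aldehyde of 8 could condense with the salicylic acid under TFAA. The fallback sets out from 12 and comes back at 17, masking the ring A hydroxyl as its methyl ether and using an acid chloride. Pinnick oxidation of 12 (NaClO2, NaH2PO4, 2-methyl-2-butene) gives 3-chloro-2,4-dimethoxy-6-pentylbenzoic acid F6. Oxalyl chloride with catalytic DMF in CH2Cl2 gives 3-chloro-2,4-dimethoxy-6-pentylbenzoyl chloride F7. This acylates the more acidic, non-chelated 4-OH of 8 (K2CO3, acetone, 0 °C → rt) to give 4-formyl-3-hydroxy-5-pentylphenyl 3-chloro-2,4-dimethoxy-6-pentylbenzoate F8. BCl3 (CH2Cl2, −78 → 0 °C) then cleaves only the methyl ether ortho to the ester carbonyl, through 4-formyl-3-hydroxy-5-pentylphenyl 3-chloro-2-[(dichloroboranyl)oxy]-4-methoxy-6-pentylbenzoate F9, and aqueous work-up gives 17.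

**Step 9** may fail through ring chlorination of the phenolic ring B by HOCl or through slow oxidation of the chelated aldehyde. The fallback sets out from 6 and comes back at 18, carrying ring B at the acid oxidation level as a benzyl ester. Carboxylation of 6 with MeOMgOCO2Me (DMF, 120 °C, then aq. HCl) gives 2,4-dihydroxy-6-pentylbenzoic acid F10. Selective carboxylate alkylation (BnBr, KHCO3, DMF, rt) gives benzyl 2,4-dihydroxy-6-pentylbenzoate F11. Coupling with 15 under the conditions of step 8 (TFAA, toluene, via 16) gives benzyl 4-[(3-chloro-2-hydroxy-4-methoxy-6-pentylbenzoyl)oxy]-2-hydroxy-6-pentylbenzoate F12. Brief hydrogenolysis (H2 1 atm, 10% Pd/C, EtOAc, rt, stopped after one equivalent of H2 to spare the aryl chloride) gives 18.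

## Further compounds

F1 | step 1 | (3,5-dimethoxyphenyl)lithium | COc1cc([Li])cc(OC)c1
F2 | step 1 | 3,5-dimethoxybenzaldehyde | COc1cc(C=O)cc(OC)c1
F3 | step 1 | 2-(3,5-dimethoxyphenyl)-1,3-dithiane | COc1cc(cc(OC)c1)C1SCCCS1
F4 | step 1 | 2-(3,5-dimethoxyphenyl)-2-lithio-1,3-dithiane | COc1cc(cc(OC)c1)C1([Li])SCCCS1
F5 | step 1 | 2-butyl-2-(3,5-dimethoxyphenyl)-1,3-dithiane | CCCCC1(SCCCS1)c1cc(OC)cc(OC)c1
F6 | step 8 | 3-chloro-2,4-dimethoxy-6-pentylbenzoic acid | CCCCCc1cc(OC)c(Cl)c(OC)c1C(=O)O
F7 | step 8 | 3-chloro-2,4-dimethoxy-6-pentylbenzoyl chloride | CCCCCc1cc(OC)c(Cl)c(OC)c1C(Cl)=O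
F8 | step 8 | 4-formyl-3-hydroxy-5-pentylphenyl 3-chloro-2,4-dimethoxy-6-pentylbenzoate | CCCCCc1cc(OC(=O)c2c(CCCCC)cc(OC)c(Cl)c2OC)cc(O)c1C=O
F9 | step 8 | 4-formyl-3-hydroxy-5-pentylphenyl 3-chloro-2-[(dichloroboranyl)oxy]-4-methoxy-6-pentylbenzoate | CCCCCc1cc(OC(=O)c2c(CCCCC)cc(OC)c(Cl)c2OB(Cl)Cl)cc(O)c1C=O
F10 | step 9 | 2,4-dihydroxy-6-pentylbenzoic acid (olivetolic acid) | CCCCCc1cc(O)cc(O)c1C(=O)O
F11 | step 9 | benzyl 2,4-dihydroxy-6-pentylbenzoate | CCCCCc1cc(O)cc(O)c1C(=O)OCc1ccccc1
F12 | step 9 | benzyl 4-[(3-chloro-2-hydroxy-4-methoxy-6-pentylbenzoyl)oxy]-2-hydroxy-6-pentylbenzoate | CCCCCc1cc(OC(=O)c2c(CCCCC)cc(OC)c(Cl)c2O)cc(O)c1C(=O)OCc1ccccc1
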